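Stripped of both aryl rings and raised to aldehyde level at C7/C7', the six-carbon core C7–C8(C9)–C8'(C9')–C7' is C2-symmetric (2R,3R)-2,3-bis(hydroxymethyl)succinaldehyde. It folds through O9→C7' and O9'→C7 into a cis-fused 3,7-dioxabicyclo[3.3.0]octane, two tetrahydrofuran rings sharing the C8–C8' bond; the strategy rests on this feature.
Late disconnections: benzoate adjustment on the free tetraol; hydrogenolysis of C7–O and C7'–O in a 2,6-diaryl furofuran; C7–aryl and C7'–aryl bonds cut back to the C2-symmetric bis-lactone and two different aryllithiums.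
Core: bis-lactone ⇒ bis-lactol ⇒ succinaldehyde + two formaldehyde (C8–C9 and C8'–C9' bonds, both stereocentres).
Ring order: the O9–C7' ring closes after the first aldol and the O9'–C7 ring after the second, both in the key step. The bicycle carries the C8/C8' relationship through both arylations, and both rings are opened again at the hydrogenolysis.

Key step: step 2

Numbering: lignan numbering is used. C7/C7' are the benzylic carbons, C8/C8' the CH stereocentres (both R in the target) and C9/C9' the CH2O carbons. The unprimed half carries the 3-hydroxy-4-methoxyphenyl ring.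
Assumption 1: the sense of induction of the (S)-catalyst follows the steric-shielding model of its E-enamines, in which the electrophile enters anti to the CPh2OSiMe3 group. With priorities CHO > CH2OH > alkyl this gives R. If the sense proved opposite, the (R)-catalyst would be used with no other change.
Assumption 2: centres at C7/C7' (lactol, hemiketal, benzylic ether) are drawn without configuration, because each is erased later in the route.

Step 1
Reactants: 1 2,5-dimethoxytetrahydrofuran (cis/trans mixture)
Product: 2 succinaldehyde (butanedial)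
Conditions: H2O, 90 °C; MeOH/H2O distilled off; CH2Cl2 extraction, short-path distillation, used at once
Reagents that add atoms: water, O
Why: Hydrolysis of a cyclic bis-acetal, driven to the dialdehyde by distilling out methanol; no stereocentre is involved.

Step 2
Reactants: 2 succinaldehyde; 3 formaldehyde (37% aqueous, two molecules incorporated)
Product: 6 (1R,5R)-3,7-dioxabicyclo[3.3.0]octane-2,6-diol (bis-lactol; lactol epimers), via formyl lactol 4 (not isolated), via open dialdehyde 5 (not isolated)
Conditions: (S)-2-[diphenyl(trimethylsilyloxy)methyl]pyrrolidine (20 mol %), 37% aq. HCHO (6 equiv), pH 7 buffer (NaH2PO4/Na2HPO4), MeCN, 0 °C → rt, 2 added by syringe pump; concentration, co-evaporation with water to strip HCHO, SiO2 (EtOAc/MeOH)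
Reagents that add atoms: formaldehyde (compound 3, two molecules), C=O
Why: Proposed new method: the pyrrolidine nitrogen condenses with one formyl group of 2 to an E-enamine whose C8 attacks formaldehyde on the face anti to the CPh2(OSiMe3) group, which forms C8–C9 and sets C8 as R under catalyst control, and hydrolysis of the iminium ion returns the amine. O9–H then adds to the remote C7'=O (5-exo-trig hemiacetal closure, first ring) to give 4, whose only free aldehyde is α-branched and therefore a poor enamine partner for this bulky amine, which shields C8 from epimerisation and from a second hydroxymethylation. Ring–chain tautomerism of 4 uncovers C7'HO for a second cycle in which the same catalyst face rule sets C8' as R while C8'–C9' forms, and 5 closes by O9→C7' and O9'→C7 additions (each 5-exo-trig) to the cis-fused bicycle 6, whose lactol carbons equilibrate freely and are erased in step 3. The closest known reaction types are the diarylprolinol silyl ether-catalysed α-hydroxymethylation of linear aldehydes with aqueous formaldehyde and the enamine additions of succinaldehyde to Michael acceptors under the same amine; running the hydroxymethylation twice on one 1,4-dialdehyde with lactol capture is new. The step needs cross-aldol over self-aldol of 2 and over Mannich-type α-methylenation, which slow addition of 2 into excess formaldehyde at pH 7 without an acid co-catalyst should secure, and it needs like over unlike diastereoselectivity, which two catalyst-controlled events of the same sense should give. The substrate reinforces this, because only the like isomer can mask both aldehydes in a cis-fused bicyclo[3.3.0] frame, so the unlike isomer stays a formyl lactol that is removed on silica, and since most wrong-face events end in that isomer the enantiomeric purity of 6 should be higher than that of a single event.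

Step 3
Reactants: 6 bis-lactol
Product: 7 (1R,5R)-3,7-dioxabicyclo[3.3.0]octane-2,6-dione (bis-lactone)
Conditions: 2,2,6,6-tetramethylpiperidine-1-oxyl (TEMPO, 20 mol %), PhI(OAc)2 (2.5 equiv), MeCN/CH2Cl2, rt; recrystallisation
Reagents that add atoms: none
Why: Oxoammonium (TEMPO/PhI(OAc)2) oxidation of lactols to lactones runs in a weakly acidic, base-free medium, so the β-acyloxy carbonyl units should not eliminate, the lactol centres are erased, and C8/C8' hold because inversion of one of them alone would demand a trans-fused bicyclo[3.3.0]octane.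

Step 4
Reactants: 8 5-bromo-2-methoxyphenol
Product: 9 2-(benzyloxy)-4-bromo-1-methoxybenzene
Conditions: BnBr, K2CO3, DMF, rt
Reagents that add atoms: benzyl bromide, BrCc1ccccc1
Why: Williamson ether synthesis of a phenoxide with a primary benzylic bromide; no stereocentre is involved.

Step 5
Reactants: 10 4-bromo-2-methoxyphenol
Product: 11 1-(benzyloxy)-4-bromo-2-methoxybenzene
Conditions: BnBr, K2CO3, DMF, rt
Reagents that add atoms: benzyl bromide, BrCc1ccccc1
Why: Williamson ether synthesis of a phenoxide with a primary benzylic bromide; no stereocentre is involved.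

Step 6
Reactants: 9 2-(benzyloxy)-4-bromo-1-methoxybenzene; 7 bis-lactone
Product: 13 (1R,5R)-6-[3-(benzyloxy)-4-methoxyphenyl]-6-hydroxy-3,7-dioxabicyclo[3.3.0]octan-2-one (hemiketal; C6 epimers), via aryllithium 12 (not isolated)
Conditions: 9, n-BuLi (1.0 equiv), THF, −78 °C; solution of 12 cannulated slowly into 7 (1.3 equiv, excess recovered), THF, −78 °C; AcOH quench at −78 °C; crude product taken on
Reagents that add atoms: none
Why: Bromine–lithium exchange followed by 1,2-addition of the aryllithium to a γ-lactone, which stops at the lithium hemiketal at −78 °C; the two carbonyl groups of C2-symmetric 7 are homotopic, so only one mono-adduct can form, slow addition into excess 7 holds back a second addition, and the new hemiketal centre C7 is uncontrolled and disappears in step 7.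

Step 7
Reactants: 13 hemiketal
Product: 14 (1R,5R)-6-[3-(benzyloxy)-4-methoxyphenyl]-3,7-dioxabicyclo[3.3.0]octan-2-one (C6 epimers)
Conditions: Et3SiH (3 equiv), BF3·OEt2 (1.5 equiv), CH2Cl2, −78 → −20 °C; aq. NaHCO3
Reagents that add atoms: none
Why: Ionic reduction of a lactol with silane and Lewis acid (the C-aryl glycoside protocol): BF3 ionises the tertiary benzylic C7–OH to an aryl-stabilised oxocarbenium ion that takes hydride from Et3SiH on the convex face, so the aryl group should end up endo, but C7 becomes CH2 in step 10 and its configuration is immaterial, while any transient C7=C8 enol ether can only reprotonate to the cis-fused frame and the lactone and benzyl ether are inert.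

Step 8
Reactants: 11 1-(benzyloxy)-4-bromo-2-methoxybenzene; 14 aryl furofuranone
Product: 16 (1R,5R)-2-[4-(benzyloxy)-3-methoxyphenyl]-6-[3-(benzyloxy)-4-methoxyphenyl]-3,7-dioxabicyclo[3.3.0]octan-2-ol (hemiketal; C2 and C6 epimers), via aryllithium 15 (not isolated)
Conditions: 11 (1.15 equiv), n-BuLi (1.15 equiv), THF, −78 °C; added to 14, THF, −78 °C; AcOH quench at −78 °C; crude product taken on
Reagents that add atoms: none
Why: Bromine–lithium exchange and 1,2-addition of an aryllithium to the one remaining γ-lactone, arrested at the lithium hemiketal at −78 °C, a standard way to unsymmetrical furofurans; the hemiketal centre C7' is uncontrolled and disappears in step 9.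

Step 9
Reactants: 16 hemiketal
Product: 17 (1R,5R)-2-[4-(benzyloxy)-3-methoxyphenyl]-6-[3-(benzyloxy)-4-methoxyphenyl]-3,7-dioxabicyclo[3.3.0]octane (C2 and C6 epimers)
Conditions: Et3SiH (3 equiv), BF3·OEt2 (1.5 equiv), CH2Cl2, −78 → −30 °C; aq. NaHCO3
Reagents that add atoms: none
Why: Ionic silane/Lewis acid reduction of the hemiketal through the C7' oxocarbenium ion, which ionises far more readily than the secondary benzylic ether at C7; epimerisation or partial reductive opening at C7 would be harmless because both benzylic centres end as CH2 in step 10.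

Step 10
Reactants: 17 diaryl furofuran
Product: 18 (2R,3R)-2-(3-hydroxy-4-methoxybenzyl)-3-(4-hydroxy-3-methoxybenzyl)butane-1,4-diol
Conditions: H2 (4 atm), 10% Pd/C, MeOH/EtOAc, rt → 40 °C
Reagents that add atoms: none
Why: Catalytic hydrogenolysis cleaves the two aryl O-benzyl ethers and then the ring C–O bonds at the electron-rich benzylic carbons C7 and C7' (the known furofuran to dibenzylbutanediol degradation), which leaves O9 and O9' as primary alcohols and does not touch C8/C8'.

Step 11
Reactants: 18 tetraol
Product: 19 (2R,3R)-2-[3-(benzoyloxy)-4-methoxybenzyl]-3-[4-(benzoyloxy)-3-methoxybenzyl]butane-1,4-diyl dibenzoate (tetrabenzoate)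
Conditions: BzCl (6 equiv), pyridine, 4-(dimethylamino)pyridine (10 mol %), CH2Cl2, 0 °C → rt
Reagents that add atoms: benzoyl chloride, O=C(Cl)c1ccccc1
Why: Exhaustive pyridine/4-(dimethylamino)pyridine-mediated acylation with an acid chloride needs no selectivity among the four hydroxyl groups and touches no stereocentre.

Step 12
Reactants: 19 tetrabenzoate
Product: 20 (2R,3R)-2-(3-hydroxy-4-methoxybenzyl)-3-(4-hydroxy-3-methoxybenzyl)butane-1,4-diyl dibenzoate (target, CNP0306197.1)
Conditions: pyrrolidine (2.5 equiv), CH2Cl2, 0 °C → rt; dilute aq. HCl wash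
Reagents that add atoms: none
Why: Chemoselective aminolysis of aryl esters: phenoxide (pKa about 10) is a far better leaving group than a primary alkoxide, so pyrrolidine should remove the two aryl benzoates at or below room temperature while the alkyl benzoates stay intact, and no stereocentre is at risk.

Compound list
1 | 2,5-dimethoxytetrahydrofuran (cis/trans mixture) | COC1CCC(OC)O1 | starting material
2 | succinaldehyde | O=CCCC=O | intermediate
3 | formaldehyde (37% aqueous) | C=O | starting material
4 | (3R)-5-hydroxytetrahydrofuran-3-carbaldehyde (formyl lactol, lactol epimers; not isolated) | O=C[C@H]1COC(O)C1 | intermediate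
5 | (2R,3R)-2,3-bis(hydroxymethyl)butanedial (open dialdehyde; not isolated) | O=C[C@@H](CO)[C@H](CO)C=O | intermediate
6 | (1R,5R)-3,7-dioxabicyclo[3.3.0]octane-2,6-diol (cis-fused bis-lactol, lactol epimers) | OC1OC[C@@H]2C(O)OC[C@H]12 | intermediate
7 | (1R,5R)-3,7-dioxabicyclo[3.3.0]octane-2,6-dione (cis-fused bis-lactone) | O=C1OC[C@@H]2C(=O)OC[C@H]12 | intermediate
8 | 5-bromo-2-methoxyphenol | COc1ccc(Br)cc1O | starting material
9 | 2-(benzyloxy)-4-bromo-1-methoxybenzene | COc1ccc(Br)cc1OCc1ccccc1 | intermediate
10 | 4-bromo-2-methoxyphenol | COc1cc(Br)ccc1O | starting material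
11 | 1-(benzyloxy)-4-bromo-2-methoxybenzene | COc1cc(Br)ccc1OCc1ccccc1 | intermediate
12 | [3-(benzyloxy)-4-methoxyphenyl]lithium (not isolated) | COc1ccc([Li])cc1OCc1ccccc1 | intermediate
13 | (1R,5R)-6-[3-(benzyloxy)-4-methoxyphenyl]-6-hydroxy-3,7-dioxabicyclo[3.3.0]octan-2-one (C6 epimers) | COc1ccc(cc1OCc1ccccc1)C1(O)OC[C@@H]2C(=O)OC[C@H]12 | intermediate
14 | (1R,5R)-6-[3-(benzyloxy)-4-methoxyphenyl]-3,7-dioxabicyclo[3.3.0]octan-2-one (C6 epimers) | COc1ccc(cc1OCc1ccccc1)C1OC[C@@H]2C(=O)OC[C@H]12 | intermediate
15 | [4-(benzyloxy)-3-methoxyphenyl]lithium (not isolated) | COc1cc([Li])ccc1OCc1ccccc1 | intermediate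
16 | (1R,5R)-2-[4-(benzyloxy)-3-methoxyphenyl]-6-[3-(benzyloxy)-4-methoxyphenyl]-3,7-dioxabicyclo[3.3.0]octan-2-ol (C2, C6 epimers) | COc1ccc(cc1OCc1ccccc1)C1OC[C@@H]2C(O)(c3ccc(OCc4ccccc4)c(OC)c3)OC[C@H]12 | intermediate
17 | (1R,5R)-2-[4-(benzyloxy)-3-methoxyphenyl]-6-[3-(benzyloxy)-4-methoxyphenyl]-3,7-dioxabicyclo[3.3.0]octane (C2, C6 epimers) | COc1ccc(cc1OCc1ccccc1)C1OC[C@@H]2C(c3ccc(OCc4ccccc4)c(OC)c3)OC[C@H]12 | intermediate
18 | (2R,3R)-2-(3-hydroxy-4-methoxybenzyl)-3-(4-hydroxy-3-methoxybenzyl)butane-1,4-diol | COc1ccc(C[C@@H](CO)[C@H](CO)Cc2ccc(O)c(OC)c2)cc1O | intermediate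
19 | (2R,3R)-2-[3-(benzoyloxy)-4-methoxybenzyl]-3-[4-(benzoyloxy)-3-methoxybenzyl]butane-1,4-diyl dibenzoate | COc1ccc(C[C@@H](COC(=O)c2ccccc2)[C@H](COC(=O)c2ccccc2)Cc2ccc(OC(=O)c3ccccc3)c(OC)c2)cc1OC(=O)c1ccccc1 | intermediate
20 | (2R,3R)-2-(3-hydroxy-4-methoxybenzyl)-3-(4-hydroxy-3-methoxybenzyl)butane-1,4-diyl dibenzoate | COc1ccc(C[C@@H](COC(=O)c2ccccc2)[C@H](COC(=O)c2ccccc2)Cc2ccc(O)c(OC)c2)cc1O | target

Total step count: 12.
Longest linear sequence: 10 steps (1, 2, 3, 6, 7, 8, 9, 10, 11, 12) from 2,5-dimethoxytetrahydrofuran. Steps 4 and 5 are side branches.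

Steps most likely to fail

Step 2 (key step).
- What may go wrong: self-aldol and oligomerisation of succinaldehyde may outrun the cross-aldol. Mannich-type dehydration may lead to α-methylene aldehydes. C8 may lose configuration through slow enamine formation at the branched aldehyde. Catalyst control may be weak in the second event, next to the resident centre. The very water-soluble product may be lost on isolation.
- Fallback, from 2 back to 6: the catalytic aldol is replaced by auxiliary-controlled azaenolate alkylation (Enders SAMP/RAMP hydrazone alkylation), with benzyloxymethyl chloride as the formaldehyde equivalent. Compound 2 is condensed with two equivalents of (R)-1-amino-2-(methoxymethyl)pyrrolidine (RAMP) to the succinaldehyde bis-RAMP-hydrazone F1. LiN(i-Pr)2 and then ClCH2OCH2Ph (THF, −100 °C) should give the mono-alkylated bis-hydrazone F2. A second round at the remaining CH2 should give the dialkylated bis-hydrazone F3, each centre being set by the auxiliary on its own hydrazone. Ozonolysis (CH2Cl2, −78 °C) releases (2R,3R)-2,3-bis(benzyloxymethyl)butanedial F4. Hydrogenolysis (H2, 10% Pd/C, EtOAc) then frees both alcohols, so that 5 forms and folds to 6.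

Step 6 (mono-arylation of the bis-lactone).
- What may go wrong: a second addition may occur at the other lactone. Enolisation at C8 may be followed by β-elimination of the carboxylate. The adduct may open to the aryl ketone and epimerise at C8.
- Fallback, from 7 (with 12) back to 14: the acyl addition is replaced by arylation of an oxocarbenium ion with a non-basic organozinc reagent that tolerates the lactone. i-Bu2AlH (1.0 equiv, CH2Cl2, −78 °C) reduces one lactone of 7 to (1R,5R)-6-hydroxy-3,7-dioxabicyclo[3.3.0]octan-2-one F5; any over-reduced material is 6 and is returned through step 3. Ac2O/pyridine gives the lactol acetate F6. Aryllithium 12 is transmetalated with ZnBr2 to [3-(benzyloxy)-4-methoxyphenyl]zinc bromide F7. BF3·OEt2 (CH2Cl2, −40 → 0 °C) ionises F6 for C-arylation by F7, as in C-aryl glycoside chemistry, and this gives 14 directly without passing through 13.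

Step 10 (double ring hydrogenolysis).
- What may go wrong: the reaction may stall after debenzylation and the first ring opening, at the stage of a monocyclic 2-aryltetrahydrofuran. Forcing conditions may saturate an aryl ring. Traces of acid may induce Friedel–Crafts closure of the benzylic position onto the other aryl ring.
- Fallback, from 17 back to 20: the ring C–O bonds are cut first with a Lewis-acidic hydride that keeps the O-benzyl groups, so that plain dibenzoylation becomes possible. LiAlH4/AlCl3 (AlH2Cl, Et2O/CH2Cl2, 0 °C → rt) coordinates each ring oxygen and delivers hydride to the p-alkoxybenzylic carbon, a mixed-hydride hydrogenolysis of electron-rich benzylic ethers. This gives (2R,3R)-2-[3-(benzyloxy)-4-methoxybenzyl]-3-[4-(benzyloxy)-3-methoxybenzyl]butane-1,4-diol F8. BzCl/pyridine gives its dibenzoate F9. Mild hydrogenolysis (H2, 1 atm, 10% Pd/C, EtOAc) removes only the two O-benzyl groups and gives 20, bypassing 18 and 19.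

Further compounds
F1 | step 2 | succinaldehyde bis-RAMP-hydrazone | COC[C@H]1CCCN1/N=C/CC/C=N/N1CCC[C@@H]1COC
F2 | step 2 | bis-RAMP-hydrazone of (2R)-2-(benzyloxymethyl)butanedial | COC[C@H]1CCCN1/N=C/[C@@H](COCc1ccccc1)C/C=N/N1CCC[C@@H]1COC
F3 | step 2 | bis-RAMP-hydrazone of (2R,3R)-2,3-bis(benzyloxymethyl)butanedial | COC[C@H]1CCCN1/N=C/[C@@H](COCc1ccccc1)[C@H](COCc1ccccc1)/C=N/N1CCC[C@@H]1COC
F4 | step 2 | (2R,3R)-2,3-bis(benzyloxymethyl)butanedial | O=C[C@@H](COCc1ccccc1)[C@H](COCc1ccccc1)C=O
F5 | step 6 | (1R,5R)-6-hydroxy-3,7-dioxabicyclo[3.3.0]octan-2-one (lactol epimers) | OC1OC[C@@H]2C(=O)OC[C@H]12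
F6 | step 6 | (1R,5R)-6-acetoxy-3,7-dioxabicyclo[3.3.0]octan-2-one (C6 epimers) | CC(=O)OC1OC[C@@H]2C(=O)OC[C@H]12
F7 | step 6 | [3-(benzyloxy)-4-methoxyphenyl]zinc bromide | COc1ccc([Zn]Br)cc1OCc1ccccc1
F8 | step 10 | (2R,3R)-2-[3-(benzyloxy)-4-methoxybenzyl]-3-[4-(benzyloxy)-3-methoxybenzyl]butane-1,4-diol | COc1ccc(C[C@@H](CO)[C@H](CO)Cc2ccc(OCc3ccccc3)c(OC)c2)cc1OCc1ccccc1
F9 | step 10 | (2R,3R)-2-[3-(benzyloxy)-4-methoxybenzyl]-3-[4-(benzyloxy)-3-methoxybenzyl]butane-1,4-diyl dibenzoate | COc1ccc(C[C@@H](COC(=O)c2ccccc2)[C@H](COC(=O)c2ccccc2)Cc2ccc(OCc3ccccc3)c(OC)c2)cc1OCc1ccccc1
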